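**Plan**

- Retrosynthesis: the C3 acetate, the side-chain angelate and the enal are traced back to a 4-methoxybenzyl ether, an aryl methyl ketone and a methyl acrylate; the dihydrofuran ring is then cut at C2–C3 and at O1–C2, a [4+1] disconnection.
- Enabling feature: C3 is benzylic, carries oxygen and lies ortho to O1, so O1–C7a–C3a–C3 is a masked O-alkyl o-quinone methide (four atoms); C2, bonded to the α-carbon of the propenal unit, is the carbanion carbon of a 2-(methoxycarbonyl)allyl sulfonium ylide (one atom).
- Forward: salicylaldehyde is acetylated at C5 and condensed with 4-methoxybenzyl alcohol and toluenesulfinic acid to the methide precursor; (2S,5S)-hexane-2,5-diol gives a C2-symmetric thiolane, which methyl 2-(bromomethyl)acrylate turns into the sulfonium salt.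
- The annulation closes the only ring made in the route, the furan ring on the purchased benzene ring; ketone reduction, ester reduction, selective oxidation to the enal, angeloylation, ether cleavage and acetylation follow.
- Stereochemistry: C2 and C3 (trans, 2S,3R) come from the (2R,5R)-thiolane in the annulation, C1′ (R) from a Corey–Bakshi–Shibata reduction, and the Z alkene from angelic acid, transferred without isomerisation.

Key step: step 6

Assumption: the (2R,5R)-thiolane is taken to deliver the (2S,3R) series; the sense of induction for this ylide is not established, and the antipodal diol is equally available should the preference be opposite.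

**Route**

Step 1
Reactants: 1 salicylaldehyde
Product: 2 5-acetyl-2-hydroxybenzaldehyde
Conditions: AcCl (1.2 equiv), AlCl3 (3.5 equiv), CH2Cl2, 0 °C to reflux; ice/aq. HCl
Reagents that add atoms: acetyl chloride, CC(=O)Cl
Why: Friedel–Crafts acylation: the aluminium phenoxide directs para to oxygen and the complexed formyl group meta, which both point to C5, as in the known acylations of salicylaldehyde with haloacetyl chlorides.

Step 2
Reactants: 2 5-acetyl-2-hydroxybenzaldehyde; 3 4-methoxybenzyl alcohol
Product: 4 1-{4-hydroxy-3-[(4-methoxybenzyloxy)(4-methylbenzenesulfonyl)methyl]phenyl}ethan-1-one (racemic at the sulfonyl-bearing carbon)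
Conditions: 3 (2 equiv), 4-MeC6H4SO2H (1.3 equiv, added in portions), MgSO4, CH2Cl2, 0 °C to rt; crystallisation
Reagents that add atoms: 4-methylbenzenesulfinic acid, Cc1ccc(cc1)S(=O)O
Why: Three-component condensation of an aldehyde, an alcohol and a sulfinic acid (hemiacetal, phenol-stabilised oxocarbenium ion, S-attack of sulfinate) gives the α-alkoxy sulfone; the ketone does not take part, and the new centre is racemic, which is of no consequence because it becomes trigonal in step 6.

Step 3
Reactants: 5 (2S,5S)-hexane-2,5-diol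
Product: 6 (2S,5S)-hexane-2,5-diyl dimethanesulfonate
Conditions: MsCl (2.4 equiv), Et3N (3 equiv), CH2Cl2, −10 to 0 °C
Reagents that add atoms: methanesulfonyl chloride, CS(=O)(=O)Cl
Why: Sulfonylation of both secondary alcohols at oxygen, which leaves the two stereocentres untouched.

Step 4
Reactants: 6 (2S,5S)-hexane-2,5-diyl dimethanesulfonate
Product: 7 (2R,5R)-2,5-dimethylthiolane
Conditions: Na2S·9H2O, DMSO, rt; pentane extraction, distillation
Reagents that add atoms: sodium sulfide, [Na+].[Na+].[S-2]
Why: Double SN2 displacement by sulfide, first intermolecular and then 5-exo-tet, inverts both centres, so the (2S,5S)-diol gives the (2R,5R)-thiolane, a known way to this sulfide.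

Step 5
Reactants: 7 (2R,5R)-2,5-dimethylthiolane; 8 methyl 2-(bromomethyl)acrylate
Product: 9 (2R,5R)-1-[2-(methoxycarbonyl)prop-2-en-1-yl]-2,5-dimethylthiolan-1-ium bromide
Conditions: acetone, rt, 48 h, dark; trituration with Et2O
Reagents that add atoms: none
Why: S-Alkylation of the sulfide by the activated allylic bromide (SN2 and SN2′ give the same salt); sulfur is not stereogenic because of the C2 axis.

Step 6
Reactants: 4 1-{4-hydroxy-3-[(4-methoxybenzyloxy)(4-methylbenzenesulfonyl)methyl]phenyl}ethan-1-one; 9 (2R,5R)-1-[2-(methoxycarbonyl)prop-2-en-1-yl]-2,5-dimethylthiolan-1-ium bromide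
Product: 13 methyl 2-[(2S,3R)-5-acetyl-3-(4-methoxybenzyloxy)-2,3-dihydro-1-benzofuran-2-yl]prop-2-enoate, via alkoxy o-quinone methide 10 (not isolated), via allyl sulfonium ylide 11 (not isolated), via phenoxide thiolanium betaine 12 (not isolated)
Conditions: 9 (1.5 equiv), Cs2CO3 (3 equiv), CH2Cl2, −20 °C, 20 min; then 4 added over 1 h; −20 °C to rt; thiolane 7 recovered
Reagents that add atoms: none
Why: Proposed new method: Cs2CO3 deprotonates the phenol of 4, the phenoxide (helped by the ether oxygen) expels toluenesulfinate to give O-alkyl o-quinone methide 10, and the same base turns 9 into ylide 11, whose sulfur-bound carbon adds to the methide carbon (C2–C3 bond, arene restored) to give betaine 12, in which the phenoxide displaces the thiolane at C2 (O1–C2 bond). The closest known reaction type is the base-mediated [4+1] annulation of sulfonium ylides with o-quinone methides released from 2-(sulfonylmethyl)phenols, which gives trans-2,3-dihydrobenzofurans, together with the use of 2-(alkoxycarbonyl)allyl onium ylides as one-carbon units; an oxygen-substituted methide and absolute control by a C2-symmetric thiolane on this ylide have not been shown. The furan ring closes by a 5-exo-tet SN2 displacement with inversion at C2. C3 is fixed in the C–C bond formation and C2 in the same event followed by the inversion: the anti-periplanar betaine needed for backside attack places the acrylate unit and the benzyloxy group on opposite faces (trans), and the trans-2,5-dimethyl groups of the thiolane, which leave sulfur non-stereogenic, screen one face of the ylide carbon and so set the absolute sense. The step needs attack through the sulfur-bound carbon of the ylide and not its CH2 terminus, direct displacement and not SN2′ closure to a seven-membered ring, and C-alkylation of the methide ahead of O-allylation of the phenoxide by the salt; preforming the ylide in excess and adding 4 slowly keeps phenoxide and sulfinate dilute, and the five-membered closure is kinetically favoured over the seven-membered one. The 5-acetyl group raises the electrophilicity of the methide, and the 4-methoxybenzyl group, unlike an acyl or silyl group, cannot migrate to the phenoxide, so C3 keeps its oxygen and never becomes a free cation.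

Step 7
Reactants: 13 methyl 2-[(2S,3R)-5-acetyl-3-(4-methoxybenzyloxy)-2,3-dihydro-1-benzofuran-2-yl]prop-2-enoate
Product: 14 methyl 2-[(2S,3R)-5-[(1R)-1-hydroxyethyl]-3-(4-methoxybenzyloxy)-2,3-dihydro-1-benzofuran-2-yl]prop-2-enoate
Conditions: (S)-2-methyl-CBS-oxazaborolidine (0.2 equiv), catecholborane (1.5 equiv), toluene, −78 to −40 °C; MeOH, aq. NaHCO3
Reagents that add atoms: none
Why: Corey–Bakshi–Shibata reduction under catalyst control: the (S)-oxazaborolidine delivers hydride to the aryl methyl ketone as it does to acetophenone, giving the (R)-carbinol, and catecholborane at low temperature leaves the acrylate untouched.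

Step 8
Reactants: 14 methyl 2-[(2S,3R)-5-[(1R)-1-hydroxyethyl]-3-(4-methoxybenzyloxy)-2,3-dihydro-1-benzofuran-2-yl]prop-2-enoate
Product: 15 (1R)-1-[(2S,3R)-2-(3-hydroxyprop-1-en-2-yl)-3-(4-methoxybenzyloxy)-2,3-dihydro-1-benzofuran-5-yl]ethan-1-ol
Conditions: i-Bu2AlH (4 equiv), CH2Cl2, −78 to −40 °C; aq. potassium sodium tartrate
Reagents that add atoms: none
Why: 1,2-Reduction of the α-substituted acrylate ester by i-Bu2AlH to the 2-substituted allylic alcohol, known to proceed without conjugate reduction at low temperature; the ethers and the stereocentres are inert.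

Step 9
Reactants: 15 (1R)-1-[(2S,3R)-2-(3-hydroxyprop-1-en-2-yl)-3-(4-methoxybenzyloxy)-2,3-dihydro-1-benzofuran-5-yl]ethan-1-ol
Product: 16 2-[(2S,3R)-5-[(1R)-1-hydroxyethyl]-3-(4-methoxybenzyloxy)-2,3-dihydro-1-benzofuran-2-yl]prop-2-enal
Conditions: TEMPO (0.1 equiv), PhI(OAc)2 (1.1 equiv), CH2Cl2, 0 °C to rt
Reagents that add atoms: none
Why: Oxoammonium oxidation (TEMPO with a hypervalent iodine co-oxidant) is selective for primary over secondary alcohols, fastest for allylic ones, and stops at the aldehyde under non-basic conditions.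

Step 10
Reactants: 16 2-[(2S,3R)-5-[(1R)-1-hydroxyethyl]-3-(4-methoxybenzyloxy)-2,3-dihydro-1-benzofuran-2-yl]prop-2-enal; 17 angelic acid, (Z)-2-methylbut-2-enoic acid
Product: 19 (1R)-1-[(2S,3R)-3-(4-methoxybenzyloxy)-2-(3-oxoprop-1-en-2-yl)-2,3-dihydro-1-benzofuran-5-yl]ethyl (2Z)-2-methylbut-2-enoate, via angelic 2,4,6-trichlorobenzoic anhydride 18 (not isolated)
Conditions: 17 (3 equiv), 2,4,6-trichlorobenzoyl chloride (3 equiv), Et3N (3 equiv), toluene, rt, 2 h; then 16, 60–75 °C
Reagents that add atoms: none
Why: Yamaguchi-type esterification through the preformed mixed anhydride without DMAP is the established way to acylate hindered alcohols with angelic acid without Z-to-E isomerisation to the tiglate, and acyl transfer to oxygen retains C1′.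

Step 11
Reactants: 19 (1R)-1-[(2S,3R)-3-(4-methoxybenzyloxy)-2-(3-oxoprop-1-en-2-yl)-2,3-dihydro-1-benzofuran-5-yl]ethyl (2Z)-2-methylbut-2-enoate
Product: 20 (1R)-1-[(2S,3R)-3-hydroxy-2-(3-oxoprop-1-en-2-yl)-2,3-dihydro-1-benzofuran-5-yl]ethyl (2Z)-2-methylbut-2-enoate
Conditions: DDQ (1.3 equiv), CH2Cl2/pH 7 phosphate buffer (10:1), 0 °C
Reagents that add atoms: none
Why: Oxidative cleavage of a 4-methoxybenzyl ether by DDQ (hydride abstraction, hydrolysis of the hemiacetal); the 4-methoxybenzylic CH2 is more electron-rich and less hindered than C3–H or C1′–H, which sit next to electron-withdrawing oxygen substituents, and the enal, ester and alkenes are inert.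

Step 12
Reactants: 20 (1R)-1-[(2S,3R)-3-hydroxy-2-(3-oxoprop-1-en-2-yl)-2,3-dihydro-1-benzofuran-5-yl]ethyl (2Z)-2-methylbut-2-enoate
Product: 21 (1R)-1-[(2S,3R)-3-acetoxy-2-(3-oxoprop-1-en-2-yl)-2,3-dihydro-1-benzofuran-5-yl]ethyl (2Z)-2-methylbut-2-enoate (CNP0294391.5)
Conditions: Ac2O, pyridine, CH2Cl2, 0 °C to rt
Reagents that add atoms: acetic anhydride, CC(=O)OC(C)=O
Why: O-Acetylation by Ac2O in pyridine; only the O–H bond reacts so C3 keeps its configuration, and DMAP is left out to avoid conjugate addition to the enal and SN2′ opening of the allylic aryl ether.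

**Compound list**

1 | salicylaldehyde | O=Cc1ccccc1O | starting material
2 | 5-acetyl-2-hydroxybenzaldehyde | CC(=O)c1ccc(O)c(C=O)c1 | intermediate
3 | 4-methoxybenzyl alcohol | COc1ccc(CO)cc1 | starting material
4 | 1-{4-hydroxy-3-[(4-methoxybenzyloxy)(4-methylbenzenesulfonyl)methyl]phenyl}ethan-1-one, racemic at the sulfonyl carbon | CC(=O)c1ccc(O)c(c1)C(OCc1ccc(OC)cc1)S(=O)(=O)c1ccc(C)cc1 | intermediate
5 | (2S,5S)-hexane-2,5-diol | C[C@H](O)CC[C@H](C)O | starting material
6 | (2S,5S)-hexane-2,5-diyl dimethanesulfonate | C[C@H](OS(C)(=O)=O)CC[C@H](C)OS(C)(=O)=O | intermediate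
7 | (2R,5R)-2,5-dimethylthiolane | C[C@@H]1CC[C@@H](C)S1 | intermediate
8 | methyl 2-(bromomethyl)acrylate | C=C(CBr)C(=O)OC | starting material
9 | (2R,5R)-1-[2-(methoxycarbonyl)prop-2-en-1-yl]-2,5-dimethylthiolan-1-ium bromide | C[C@@H]1CC[C@@H](C)[S+]1CC(=C)C(=O)OC.[Br-] | intermediate
10 | 4-acetyl-6-[(4-methoxybenzyloxy)methylidene]cyclohexa-2,4-dien-1-one, alkene geometry not assigned | CC(=O)C1=CC(=COCc2ccc(OC)cc2)C(=O)C=C1 | intermediate (not isolated)
11 | ylide of 9, carbanion on the sulfur-bound allylic carbon | C[C@@H]1CC[C@@H](C)[S+]1[CH-]C(=C)C(=O)OC | intermediate (not isolated)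
12 | phenoxide thiolanium betaine, the C–C adduct of 10 and 11; future C3 as in 13, future C2 still bonded to sulfur | C=C(C(=O)OC)[C@H]([C@H](OCc1ccc(OC)cc1)c1cc(C(C)=O)ccc1[O-])[S+]1[C@H](C)CC[C@H]1C | intermediate (not isolated)
13 | methyl 2-[(2S,3R)-5-acetyl-3-(4-methoxybenzyloxy)-2,3-dihydro-1-benzofuran-2-yl]prop-2-enoate | C=C(C(=O)OC)[C@@H]1Oc2ccc(C(C)=O)cc2[C@H]1OCc1ccc(OC)cc1 | intermediate
14 | methyl 2-[(2S,3R)-5-[(1R)-1-hydroxyethyl]-3-(4-methoxybenzyloxy)-2,3-dihydro-1-benzofuran-2-yl]prop-2-enoate | C=C(C(=O)OC)[C@@H]1Oc2ccc([C@@H](C)O)cc2[C@H]1OCc1ccc(OC)cc1 | intermediate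
15 | (1R)-1-[(2S,3R)-2-(3-hydroxyprop-1-en-2-yl)-3-(4-methoxybenzyloxy)-2,3-dihydro-1-benzofuran-5-yl]ethan-1-ol | C=C(CO)[C@@H]1Oc2ccc([C@@H](C)O)cc2[C@H]1OCc1ccc(OC)cc1 | intermediate
16 | 2-[(2S,3R)-5-[(1R)-1-hydroxyethyl]-3-(4-methoxybenzyloxy)-2,3-dihydro-1-benzofuran-2-yl]prop-2-enal | C=C(C=O)[C@@H]1Oc2ccc([C@@H](C)O)cc2[C@H]1OCc1ccc(OC)cc1 | intermediate
17 | angelic acid, (Z)-2-methylbut-2-enoic acid | C/C=C(/C)C(=O)O | starting material
18 | angelic 2,4,6-trichlorobenzoic anhydride | C/C=C(/C)C(=O)OC(=O)c1c(Cl)cc(Cl)cc1Cl | intermediate (not isolated)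
19 | (1R)-1-[(2S,3R)-3-(4-methoxybenzyloxy)-2-(3-oxoprop-1-en-2-yl)-2,3-dihydro-1-benzofuran-5-yl]ethyl (2Z)-2-methylbut-2-enoate | C=C(C=O)[C@@H]1Oc2ccc([C@@H](C)OC(=O)/C(C)=C\C)cc2[C@H]1OCc1ccc(OC)cc1 | intermediate
20 | (1R)-1-[(2S,3R)-3-hydroxy-2-(3-oxoprop-1-en-2-yl)-2,3-dihydro-1-benzofuran-5-yl]ethyl (2Z)-2-methylbut-2-enoate | C=C(C=O)[C@@H]1Oc2ccc([C@@H](C)OC(=O)/C(C)=C\C)cc2[C@H]1O | intermediate
21 | (1R)-1-[(2S,3R)-3-acetoxy-2-(3-oxoprop-1-en-2-yl)-2,3-dihydro-1-benzofuran-5-yl]ethyl (2Z)-2-methylbut-2-enoate | C=C(C=O)[C@@H]1Oc2ccc([C@@H](C)OC(=O)/C(C)=C\C)cc2[C@H]1OC(C)=O | target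

**Step count**

Total steps: 12.
Longest linear sequence: 10 steps (steps 3, 4, 5, 6, 7, 8, 9, 10, 11, 12, from diol 5).

**Steps most likely to fail**

1. Step 6 (the annulation). The methide may be recaptured by sulfinate or carbonate, the phenoxide may be O-allylated by the salt before the methide forms, or the thiolane may give low facial selectivity on this allyl ylide. The fallback uses a known annulation and sets out from aldehyde 2 and salt 9. Salicylaldehydes react with sulfonium ylides by addition to the formyl group followed by 5-exo-tet closure of the phenoxide on the sulfur-bearing carbon, to give trans-2,3-dihydrobenzofuran-3-ols. With Cs2CO3 in MeCN this should give methyl 2-[(2S,3R)-5-acetyl-3-hydroxy-2,3-dihydro-1-benzofuran-2-yl]prop-2-enoate F1. Etherification of the C3 hydroxyl with 4-methoxybenzyl 2,2,2-trichloroacetimidate and catalytic camphorsulfonic acid in CH2Cl2 then returns to the route at 13. The oxygen at C3 now comes from the aldehyde, no sulfone or methide is involved, and the absolute sense again rests on the thiolane, here in its established role in ylide additions to aldehydes.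

2. Step 2 (the α-alkoxy sulfone). The hydrogen-bonded hydroxy aldehyde may condense more slowly than 4-methoxybenzyl alcohol is consumed by the sulfinic acid (benzylic sulfone formation), and the free-phenol product may lose sulfinic acid during purification. The fallback sets out from 2. Silylation with i-Pr3SiCl and imidazole in DMF should give 5-acetyl-2-(triisopropylsilyloxy)benzaldehyde F2, an aldehyde without the internal hydrogen bond. The same condensation with 3 and 4-methylbenzenesulfinic acid should give 1-{3-[(4-methoxybenzyloxy)(4-methylbenzenesulfonyl)methyl]-4-(triisopropylsilyloxy)phenyl}ethan-1-one F3, which has no free phenol and can be chromatographed. Desilylation with Bu4NF buffered by AcOH in THF at 0 °C, which keeps the phenol protonated, returns to the route at 4.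

3. Step 9 (the selective oxidation). The electron-rich secondary benzylic alcohol may be oxidised back to the ketone alongside the primary allylic alcohol. The fallback removes the selectivity question by protection and sets out from 14. Silylation with t-BuMe2SiOTf and 2,6-lutidine at −78 °C should give methyl 2-[(2S,3R)-5-[(1R)-1-(tert-butyldimethylsilyloxy)ethyl]-3-(4-methoxybenzyloxy)-2,3-dihydro-1-benzofuran-2-yl]prop-2-enoate F4. Reduction with i-Bu2AlH should give 2-[(2S,3R)-5-[(1R)-1-(tert-butyldimethylsilyloxy)ethyl]-3-(4-methoxybenzyloxy)-2,3-dihydro-1-benzofuran-2-yl]prop-2-en-1-ol F5. Oxidation of its only free hydroxyl with MnO2 should give 2-[(2S,3R)-5-[(1R)-1-(tert-butyldimethylsilyloxy)ethyl]-3-(4-methoxybenzyloxy)-2,3-dihydro-1-benzofuran-2-yl]prop-2-enal F6. HF·pyridine in THF/pyridine then returns to the route at 16.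

**Further compounds**

F1 | step 6 | methyl 2-[(2S,3R)-5-acetyl-3-hydroxy-2,3-dihydro-1-benzofuran-2-yl]prop-2-enoate | C=C(C(=O)OC)[C@@H]1Oc2ccc(C(C)=O)cc2[C@H]1O
F2 | step 2 | 5-acetyl-2-(triisopropylsilyloxy)benzaldehyde | CC(=O)c1ccc(O[Si](C(C)C)(C(C)C)C(C)C)c(C=O)c1
F3 | step 2 | 1-{3-[(4-methoxybenzyloxy)(4-methylbenzenesulfonyl)methyl]-4-(triisopropylsilyloxy)phenyl}ethan-1-one | CC(=O)c1ccc(O[Si](C(C)C)(C(C)C)C(C)C)c(c1)C(OCc1ccc(OC)cc1)S(=O)(=O)c1ccc(C)cc1
F4 | step 9 | methyl 2-[(2S,3R)-5-[(1R)-1-(tert-butyldimethylsilyloxy)ethyl]-3-(4-methoxybenzyloxy)-2,3-dihydro-1-benzofuran-2-yl]prop-2-enoate | C=C(C(=O)OC)[C@@H]1Oc2ccc([C@@H](C)O[Si](C)(C)C(C)(C)C)cc2[C@H]1OCc1ccc(OC)cc1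
F5 | step 9 | 2-[(2S,3R)-5-[(1R)-1-(tert-butyldimethylsilyloxy)ethyl]-3-(4-methoxybenzyloxy)-2,3-dihydro-1-benzofuran-2-yl]prop-2-en-1-ol | C=C(CO)[C@@H]1Oc2ccc([C@@H](C)O[Si](C)(C)C(C)(C)C)cc2[C@H]1OCc1ccc(OC)cc1
F6 | step 9 | 2-[(2S,3R)-5-[(1R)-1-(tert-butyldimethylsilyloxy)ethyl]-3-(4-methoxybenzyloxy)-2,3-dihydro-1-benzofuran-2-yl]prop-2-enal | C=C(C=O)[C@@H]1Oc2ccc([C@@H](C)O[Si](C)(C)C(C)(C)C)cc2[C@H]1OCc1ccc(OC)cc1
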